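| flask | Z | X | L | remark | time |
|---|---|---|---|---|---|
| autumn | 39 mM | 1.2 equiv | 12 mM | run made earlier |  |
| midnight | 78 mM | 1.2 equiv | 7.8 mM | run made earlier |  |
| maple | 39 mM | 1.20 equiv | 7.80 mM |  | 2.5 h |
| alder | 39 mM | 2.40 equiv | 7.80 mM |  | 2.5 h |
| oak | 39 mM | 4.80 equiv | 7.80 mM |  | 2.5 h |

| run | time / min | Z / % | G / % |
|---|---|---|---|
| autumn | 8.00 | 85.9 | 10.7 |
| autumn | 15.0 | 77.3 | 17.7 |
| autumn | 25.0 | 67.7 | 24.2 |
| autumn | 50.0 | 54.6 | 33.7 |
| autumn | 90.0 | 43.5 | 39.9 |
| midnight | 8.00 | 75.2 | 18.9 |
| midnight | 15.0 | 63.2 | 28.6 |
| midnight | 25.0 | 51.8 | 35.9 |
| midnight | 50.0 | 38.2 | 45.4 |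
| midnight | 90.0 | 29.2 | 51.4 |

(each reading ± 0.3 percentage points)

- in percentages every species weighs as the Z in it: one D counts as two
- the earlier runs were read with a standard deviation of 0.3 percentage points
- steps thought possible: X + E <-> Q; 2 Z -> D; X + L -> J; Z + X -> E + G

- part of the Z that has reacted at the end, maple
- part of the Z that has reacted at the end, alder
- part of the Z that has reacted at the end, oak
- what raising the equivalents of X from its lowest to its highest value here does to the part of the Z that has reacted (changes below 5 percentage points count as none) (it rises / it falls / no change)

- G slows in both earlier runs while Z is still there: the last reading of the autumn run has 39.9% G beside 43.5% Z, and that of the midnight run has 51.4% G beside 29.2% Z.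
- I read this as a shortage of X: each G releases an E that can hold a further X as Q, and each L can take one X as J.
- My one number, 50.0% for maple, is the X budget: the charged [X] minus the charged [L], halved, then divided by the charged [Z], which is the share of Z that can become G before free X is gone if each L takes one X as J and each E takes one X as Q.
- The same sum gives 44.6% for the autumn run and 55.0% for the midnight run, and the last G reading stands below the budget in each.
- One number is not enough, since the budget counts G and not Z lost: by its last reading the autumn run has also lost 16.6% of its Z without G, which I take for D, so as a rough estimate I reckon 66.6% reacted in maple, with X as the limiting reagent.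
- Alder has a budget of 110% and oak 230%, both above the whole of Z, so there the budget predicts no stall but gives no figure, and I expect the reacted part to rise with X.
- The forecast gives 70%, 92% and 99.7%, with the trend it rises, on this ground: “Each G therefore costs nearly two X, and L takes its share as well.” For maple, its figure differs from my 66.6%.
- The flasks give 66.3% in maple, 89.9% in alder and 99.8% in oak, and the trend is it rises, by 34 percentage points, so the forecast holds.

    X + E ⇌ Q, settled at all times (K = 37000 M⁻¹)
    2 Z → D (k = 3.50 M⁻¹ h⁻¹)
    X + L → J (k = 57.0 M⁻¹ h⁻¹)
    Z + X → E + G (k = 22.0 M⁻¹ h⁻¹)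

- The equivalents of X are the main reason for that rise: oak reacts 99.8%, against 66.3% without the difference in X. Maple ends with 46.7% G against its budget of 50.0%, with 8.1% of its X free beside 34% of its Z. A neighbour of alder, charged with 0.600 equiv of X, has a budget of 20.0%; 44.8% of its L still stands, so with the 4.30 mM of J formed in place of the charged [L] the budget reads 24.5%, and that neighbour ends with 23.6% G.

The numbers in the tables come from a simulation from invented constants.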